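(The numbers in the tables were computed for an exercise; scatter was added.)

Target beyond the substrate charged is impossible, so test two things that may hold these flasks short of that wall: time, and the charge of what the substrate needs. Reckon each end, then join them.

in all of them: substrate 0.40 M
- west: reagent 0.48 M; scavenger 0.54 M; free catalyst 4 mM; run made earlier
- south-east: reagent 0.48 M; scavenger 0.86 M; free catalyst 4 mM; run made earlier
- amber: reagent 0.480 M; scavenger 0.600 M; free catalyst 4.0 mM; time 40 min
- grey: reagent 0.480 M; scavenger 0.400 M; free catalyst 4.0 mM; time 40 min

| run | time / min | substrate / % | target / % |
|---|---|---|---|
| west | 5.00 | 64.4 | 34.2 |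
| west | 10.0 | 41.1 | 58.3 |
| west | 15.0 | 23.0 | 77.7 |
| west | 20.0 | 11.5 | 89.4 |
| south-east | 2.50 | 80.7 | 20.8 |
| south-east | 8.00 | 49.2 | 52.0 |
| south-east | 12.0 | 30.9 | 68.4 |
| south-east | 20.0 | 10.3 | 89.7 |

(standard deviation of a reading: 1 percentage point)

- part of the substrate that has reacted at the end, amber
- part of the substrate that has reacted at the end, grey
- what raising the concentration of scavenger from its lowest to its highest value here does to the part of the substrate that has reacted (changes below 5 percentage points count as none) (no change / it rises / it falls)

Start with time. Take the last two readings of the west run: substrate goes from 23.0% to 11.5% between 15.0 min and 20.0 min, so the tail constant k, the fractional loss of remaining substrate per minute, reads 0.139 min⁻¹. The last two south-east readings, with 0.86 M of scavenger against 0.54 M, give 0.137 min⁻¹, so treat scavenger in that range as leaving the tail alone. Carry k from the last west reading to 40 min: 0.719% of the substrate remains. Commit to 99.3% reacted in amber and in grey, with a change below 5 percentage points.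

Now test the charges, since that extrapolation assumes supply holds. Reagent was never read, so assume one reagent per substrate. Divide reagent charge by substrate charge: 120%. Call this the reagent ceiling C, the share of the substrate the reagent can serve. In amber and grey it stands above the substrate charged, so on that assumption substrate, not reagent, is the limiting reagent. The weak link is grey, whose 0.400 M of scavenger lies below both runs. Forge it the same way, assuming one scavenger per substrate: the ratio is 100%, just enough, so on that assumption the time reckoning stands.

The forecast gives 99% for amber, 97% for grey, lower than my grey figure, and no change, calling grey “(1.0 equiv) is just sufficient, though untested”.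

The flask gives 99.8% in amber and 99.7% in grey, and no change, with a change of 0.094 points.

    reagent + free catalyst → catalyst intermediate A (k = 1.24 M⁻¹ s⁻¹)
    substrate + catalyst intermediate A → catalyst intermediate B (k = 1.00 M⁻¹ s⁻¹)
    catalyst intermediate B → released group + catalyst intermediate C (k = 0.971 s⁻¹)
    catalyst intermediate C → catalyst intermediate D (k = 0.517 s⁻¹)
    catalyst intermediate D → free catalyst + target (k = 5.61 s⁻¹)
    reagent + released group ⇌ idle adduct, settled at all times (K = 400 M⁻¹)
    scavenger + released group → scavenged by-product (k = 0.718 M⁻¹ s⁻¹)

Read C on amber first: serving the substrate at one per substrate should leave 16.7% of the reagent in all its forms, and amber has 16% of its charge left free at 40.0 min, beside 0.00168 M of idle adduct and 99.0% of the catalyst as catalyst intermediate A. Now take the neighbouring flask, like grey but with 1.6 M of substrate. There C falls to 30.0%, below the substrate charged. That flask reaches 28.3% reacted at 40 min, with 0% of its scavenger and 0.43% of its reagent left.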